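**Retrosynthetic overview**

- The target is opened first at the two protecting groups (benzyl ether on the 4''-phenol, acetonide on the 7'',9''-diol), then at O1–C2 of ring C, which leads back to a 2',4',6'-trihydroxychalcone.
- The strategy rests on ring A (C4a, C5, C6, C7, C8, C8a): a phloroglucinol with oxygen on C5, C7 and C8a and the C4 carbonyl on C4a, which is the pattern of a tetraketide folded by Claisen condensation. Ring A is therefore cut at C4a–C8a to give a linear methyl 9-aryl-3,5,7-trioxonon-8-enoate.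
- The triketo ester comes from a cinnamoyl N-methoxy-N-methylamide (Heck reaction on the ring B bromide) and the trianion of methyl 3,5-dioxohexanoate (from triacetic acid lactone).
- The side chain is made on the ring B bromophenol: Williamson ether (C8''–O), then an auxiliary-controlled anti-aldol with 4-(benzyloxy)benzaldehyde (C7''–C8'', both stereocentres), reduction and acetonide formation.
- Ring order: ring B is bought, ring A is closed in the Claisen folding, ring C is closed last by oxidative cyclisation.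

Key step: step 9

Remark on the chemistry: the polycarbonyl compounds are drawn as keto tautomers although they exist largely as enols; the trihydroxychalcone may partly close to its flavanone on isolation, which is harmless because the flavanone is the intermediate of the following step.

**Step 1**
Reactants: 1 4-bromo-2,6-dimethoxyphenol; 2 ethyl bromoacetate
Product: 4 2-(4-bromo-2,6-dimethoxyphenoxy)acetic acid, via ethyl ester 3 (not isolated)
Conditions: K2CO3, DMF, 60 °C; then 2 M aq. NaOH, rt; HCl to pH 2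
Reagents that add atoms: sodium hydroxide, [Na+].[OH-]
Why: Williamson etherification of the phenoxide with a primary α-bromo ester followed by saponification; the hindered phenol still alkylates readily at an unhindered, carbonyl-activated carbon.

**Step 2**
Reactants: 4 2-(4-bromo-2,6-dimethoxyphenoxy)acetic acid; 5 (S)-4-benzyloxazolidin-2-one
Product: 7 (S)-4-benzyl-3-[2-(4-bromo-2,6-dimethoxyphenoxy)acetyl]oxazolidin-2-one, via mixed pivalic anhydride 6 (not isolated)
Conditions: PivCl, Et3N, THF, −20 °C; then LiCl, 5, −20 °C → rt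
Reagents that add atoms: none
Why: Mixed-anhydride N-acylation of the oxazolidinone (LiCl/Et3N activation), in which the nucleophile attacks the less hindered aryloxyacetyl carbonyl; no stereocentre is formed or touched.

**Step 3**
Reactants: 7 (S)-4-benzyl-3-[2-(4-bromo-2,6-dimethoxyphenoxy)acetyl]oxazolidin-2-one; 8 4-(benzyloxy)benzaldehyde
Product: 10 (S)-4-benzyl-3-[(2R,3R)-3-[4-(benzyloxy)phenyl]-2-(4-bromo-2,6-dimethoxyphenoxy)-3-hydroxypropanoyl]oxazolidin-2-one, via TMS ether 9 (not isolated)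
Conditions: MgCl2 (20 mol %), Et3N, TMSCl, EtOAc, rt; then 1 M aq. HCl–THF (1:5), 0 °C
Reagents that add atoms: none
Why: Evans magnesium halide-catalysed direct anti-aldol: Et3N enolises the MgCl2-chelated imide to the Z-enolate, which adds to the aldehyde on the face opposite the C4 benzyl group through a boat-like transition state, so that C2 (R, the future C8'') and C3 (R, the future C7'') are set 2,3-anti under auxiliary control, while TMSCl silylates the magnesium aldolate, turns the catalyst over and blocks retro-aldol equilibration.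

**Step 4**
Reactants: 10 (S)-4-benzyl-3-[(2R,3R)-3-[4-(benzyloxy)phenyl]-2-(4-bromo-2,6-dimethoxyphenoxy)-3-hydroxypropanoyl]oxazolidin-2-one
Product: 11 (1R,2S)-1-[4-(benzyloxy)phenyl]-2-(4-bromo-2,6-dimethoxyphenoxy)propane-1,3-diol
Conditions: LiBH4, THF–MeOH, 0 °C; aq. work-up
Reagents that add atoms: none
Why: LiBH4 reduces the exocyclic imide carbonyl to the primary alcohol and releases the auxiliary; neither stereocentre is touched (the descriptor at the aryloxy carbon changes from R to S only because the CIP priorities change), and the aryl bromide and benzyl ether are inert to borohydride.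

**Step 5**
Reactants: 11 (1R,2S)-1-[4-(benzyloxy)phenyl]-2-(4-bromo-2,6-dimethoxyphenoxy)propane-1,3-diol
Product: 12 (4R,5S)-4-[4-(benzyloxy)phenyl]-5-(4-bromo-2,6-dimethoxyphenoxy)-2,2-dimethyl-1,3-dioxane
Conditions: 2,2-dimethoxypropane, PPTS (cat.), CH2Cl2, rt
Reagents that add atoms: 2,2-dimethoxypropane, COC(C)(C)OC
Why: Acid-catalysed transacetalisation of the 1,3-diol gives the six-membered acetonide, in which the erythro relationship places aryl and aryloxy both equatorial (trans-4,5); PPTS is too weak to ionise the p-alkoxybenzylic C–O bond, so C7'' should not epimerise.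

**Step 6**
Reactants: 12 (4R,5S)-4-[4-(benzyloxy)phenyl]-5-(4-bromo-2,6-dimethoxyphenoxy)-2,2-dimethyl-1,3-dioxane; 13 N-methoxy-N-methylacrylamide
Product: 14 (E)-3-[4-{[(4R,5S)-4-[4-(benzyloxy)phenyl]-2,2-dimethyl-1,3-dioxan-5-yl]oxy}-3,5-dimethoxyphenyl]-N-methoxy-N-methylprop-2-enamide
Conditions: Pd(OAc)2 (5 mol %), P(o-tol)3, Et3N, DMF, 100 °C
Reagents that add atoms: none
Why: Mizoroki–Heck reaction: oxidative addition of the unhindered aryl bromide to zerovalent palladium (formed in situ from Pd(OAc)2 and the phosphine), syn-carbopalladation of the acrylamide and syn-β-hydride elimination give the E-cinnamoyl amide; acetonide, benzyl ether and the N–O bond are inert.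

**Step 7**
Reactants: 15 triacetic acid lactone (4-hydroxy-6-methyl-2H-pyran-2-one)
Product: 16 methyl 3,5-dioxohexanoate
Conditions: Mg(OMe)2, MeOH, reflux; cold dil. HCl
Reagents that add atoms: magnesium methoxide, C[O-].C[O-].[Mg+2]; methanol, CO
Why: Magnesium methoxide opens the enol lactone by methanolysis and holds the diketo ester as its magnesium chelate, which prevents re-lactonisation; a known transformation of this pyranone with no stereochemical issue.

**Step 8**
Reactants: 16 methyl 3,5-dioxohexanoate (2 equiv); 14 (E)-cinnamoyl N-methoxy-N-methylamide from step 6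
Product: 18 methyl (E)-9-[4-{[(4R,5S)-4-[4-(benzyloxy)phenyl]-2,2-dimethyl-1,3-dioxan-5-yl]oxy}-3,5-dimethoxyphenyl]-3,5,7-trioxonon-8-enoate, via trilithium trianion 17 (not isolated)
Conditions: LDA (3.3 equiv per 16), THF, −78 → 0 °C; then 14, −78 → −20 °C; AcOH, −78 °C
Reagents that add atoms: none
Why: Acylation of a 1,3,5-tricarbonyl trianion: the last-formed, most basic terminal carbanion (C6) adds 1,2 to the N-methoxy-N-methylamide, whose lithium-chelated tetrahedral adduct survives until the acid quench, so over-addition and proton transfer from the product should not interfere, and the enone double bond and the acetal stereocentres are untouched.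

**Step 9**
Reactants: 18 methyl (E)-9-aryl-3,5,7-trioxonon-8-enoate from step 8
Product: 19 (E)-3-[4-{[(4R,5S)-4-[4-(benzyloxy)phenyl]-2,2-dimethyl-1,3-dioxan-5-yl]oxy}-3,5-dimethoxyphenyl]-1-(2,4,6-trihydroxyphenyl)prop-2-en-1-one
Conditions: Mg(OMe)2 (6 equiv), MeOH, rt → 50 °C, N2; then 1 M aq. HCl to pH 5, 0 °C
Reagents that add atoms: none
Why: In methanolic Mg(OMe)2 the triketo ester is held as a magnesium-chelated polyenolate whose 5,7-diketone unit is enolised, so the carbon between these carbonyls (chain C6, the future C4a) adds to the magnesium-bound ester carbonyl (chain C1, the future C8a), methoxide is lost and the resulting 2-cinnamoylcyclohexane-1,3,5-trione tautomerises to the aromatic trihydroxychalcone. The closest known reaction type is the Claisen (Dieckmann-type) cyclisation of 3,5,7-trioxoalkanoate esters to acylphloroglucinols under magnesium methoxide. Ring A closes in a 6-exo-trig mode (enolate carbon onto the ester carbonyl, the carbonyl oxygen exocyclic); no stereocentre is formed, and the two side-chain stereocentres are acetal-bound carbons without acidic hydrogens, so they are not at risk in base. The step needs Claisen C-acylation to win over aldol attack of the chain C2 carbanion on the C7 ketone, over carbon or oxygen conjugate addition to C9 and over O-acylation to a 4-hydroxy-2-pyranone. The substrate secures this because the C7 carbonyl and the enone are tied up as a chelated, cross-conjugated diketonate further deactivated by the electron-rich aryl group, because aldol and oxa-Michael adducts are reversible under these conditions, and because only the Claisen product falls irreversibly to an aromatic acylphloroglucinolate.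

**Step 10**
Reactants: 19 2',4',6'-trihydroxychalcone from step 9
Product: 21 2-[4-{[(4R,5S)-4-[4-(benzyloxy)phenyl]-2,2-dimethyl-1,3-dioxan-5-yl]oxy}-3,5-dimethoxyphenyl]-5,7-dihydroxy-4H-chromen-4-one, via flavanone 20 (not isolated)
Conditions: I2 (1.1 equiv), pyridine, 90 °C, N2
Reagents that add atoms: none
Why: Pyridine closes ring C by 6-endo-trig oxa-Michael addition of either of the two equivalent ortho hydroxyls to the enone (flavanone), and iodination at C3 through the enol followed by pyridine-mediated loss of HI gives the flavone, as known for 5,7-dihydroxyflavanones; the transient C2 stereocentre is destroyed and the basic medium leaves acetonide and benzyl ether intact.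

**Step 11**
Reactants: 21 5,7-dihydroxyflavone acetonide from step 10
Product: 22 2-[4-{[(1R,2S)-1-[4-(benzyloxy)phenyl]-1,3-dihydroxypropan-2-yl]oxy}-3,5-dimethoxyphenyl]-5,7-dihydroxy-4H-chromen-4-one
Conditions: AcOH–H2O–THF (3:1:1), 40 °C
Reagents that add atoms: none
Why: Mild acetal hydrolysis: protonation and cleavage take place at the isopropylidene carbon, not at C7'' or C8'', so both stereocentres are retained, and the weak acid in a water-rich medium should not ionise the p-alkoxybenzylic alcohol.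

**Step 12**
Reactants: 22 4''-O-benzyl flavonolignan diol from step 11
Product: 23 (−)-(7''R,8''S)-4'',5,7-trihydroxy-3',5'-dimethoxy-4',8''-oxyflavonolignan-7'',9''-diol
Conditions: H2 (1 atm), Pd/C (10 wt %), THF–MeOH, rt
Reagents that add atoms: none
Why: Catalytic hydrogenolysis of the benzyl aryl ether on Pd/C under neutral conditions is much faster than hydrogenolysis of the β-oxygenated secondary benzylic alcohol or reduction of the chromone C2–C3 double bond, so stopping after one equivalent of H2 should deliver the target with (7''R,8''S) unchanged.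

**Compound list**

1 | 4-bromo-2,6-dimethoxyphenol | COc1cc(Br)cc(OC)c1O | starting material
2 | ethyl bromoacetate | CCOC(=O)CBr | starting material
3 | ethyl 2-(4-bromo-2,6-dimethoxyphenoxy)acetate | CCOC(=O)COc1c(OC)cc(Br)cc1OC | intermediate
4 | 2-(4-bromo-2,6-dimethoxyphenoxy)acetic acid | OC(=O)COc1c(OC)cc(Br)cc1OC | intermediate
5 | (S)-4-benzyloxazolidin-2-one | O=C1OC[C@H](Cc2ccccc2)N1 | starting material
6 | 2-(4-bromo-2,6-dimethoxyphenoxy)acetic pivalic anhydride | CC(C)(C)C(=O)OC(=O)COc1c(OC)cc(Br)cc1OC | intermediate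
7 | (S)-4-benzyl-3-[2-(4-bromo-2,6-dimethoxyphenoxy)acetyl]oxazolidin-2-one | COc1cc(Br)cc(OC)c1OCC(=O)N1[C@@H](Cc2ccccc2)COC1=O | intermediate
8 | 4-(benzyloxy)benzaldehyde | O=Cc1ccc(OCc2ccccc2)cc1 | starting material
9 | (S)-4-benzyl-3-[(2R,3R)-3-[4-(benzyloxy)phenyl]-2-(4-bromo-2,6-dimethoxyphenoxy)-3-(trimethylsilyloxy)propanoyl]oxazolidin-2-one | COc1cc(Br)cc(OC)c1O[C@@H](C(=O)N1[C@@H](Cc2ccccc2)COC1=O)[C@H](O[Si](C)(C)C)c1ccc(OCc2ccccc2)cc1 | intermediate
10 | (S)-4-benzyl-3-[(2R,3R)-3-[4-(benzyloxy)phenyl]-2-(4-bromo-2,6-dimethoxyphenoxy)-3-hydroxypropanoyl]oxazolidin-2-one | COc1cc(Br)cc(OC)c1O[C@@H](C(=O)N1[C@@H](Cc2ccccc2)COC1=O)[C@H](O)c1ccc(OCc2ccccc2)cc1 | intermediate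
11 | (1R,2S)-1-[4-(benzyloxy)phenyl]-2-(4-bromo-2,6-dimethoxyphenoxy)propane-1,3-diol | COc1cc(Br)cc(OC)c1O[C@@H](CO)[C@H](O)c1ccc(OCc2ccccc2)cc1 | intermediate
12 | (4R,5S)-4-[4-(benzyloxy)phenyl]-5-(4-bromo-2,6-dimethoxyphenoxy)-2,2-dimethyl-1,3-dioxane | COc1cc(Br)cc(OC)c1O[C@H]1COC(C)(C)O[C@@H]1c1ccc(OCc2ccccc2)cc1 | intermediate
13 | N-methoxy-N-methylacrylamide | C=CC(=O)N(C)OC | starting material
14 | (E)-3-[4-{[(4R,5S)-4-[4-(benzyloxy)phenyl]-2,2-dimethyl-1,3-dioxan-5-yl]oxy}-3,5-dimethoxyphenyl]-N-methoxy-N-methylprop-2-enamide | CON(C)C(=O)/C=C/c1cc(OC)c(O[C@H]2COC(C)(C)O[C@@H]2c2ccc(OCc3ccccc3)cc2)c(OC)c1 | intermediate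
15 | triacetic acid lactone (4-hydroxy-6-methyl-2H-pyran-2-one) | CC1=CC(O)=CC(=O)O1 | starting material
16 | methyl 3,5-dioxohexanoate | COC(=O)CC(=O)CC(C)=O | intermediate
17 | trilithium trianion of methyl 3,5-dioxohexanoate | [Li+].[Li+].[Li+].[CH2-]C(=O)[CH-]C(=O)[CH-]C(=O)OC | intermediate
18 | methyl (E)-9-[4-{[(4R,5S)-4-[4-(benzyloxy)phenyl]-2,2-dimethyl-1,3-dioxan-5-yl]oxy}-3,5-dimethoxyphenyl]-3,5,7-trioxonon-8-enoate | COC(=O)CC(=O)CC(=O)CC(=O)/C=C/c1cc(OC)c(O[C@H]2COC(C)(C)O[C@@H]2c2ccc(OCc3ccccc3)cc2)c(OC)c1 | intermediate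
19 | (E)-3-[4-{[(4R,5S)-4-[4-(benzyloxy)phenyl]-2,2-dimethyl-1,3-dioxan-5-yl]oxy}-3,5-dimethoxyphenyl]-1-(2,4,6-trihydroxyphenyl)prop-2-en-1-one | COc1cc(/C=C/C(=O)c2c(O)cc(O)cc2O)cc(OC)c1O[C@H]1COC(C)(C)O[C@@H]1c1ccc(OCc2ccccc2)cc1 | intermediate
20 | 2-[4-{[(4R,5S)-4-[4-(benzyloxy)phenyl]-2,2-dimethyl-1,3-dioxan-5-yl]oxy}-3,5-dimethoxyphenyl]-5,7-dihydroxychroman-4-one (both C2 epimers) | COc1cc(C2CC(=O)c3c(O)cc(O)cc3O2)cc(OC)c1O[C@H]1COC(C)(C)O[C@@H]1c1ccc(OCc2ccccc2)cc1 | intermediate
21 | 2-[4-{[(4R,5S)-4-[4-(benzyloxy)phenyl]-2,2-dimethyl-1,3-dioxan-5-yl]oxy}-3,5-dimethoxyphenyl]-5,7-dihydroxy-4H-chromen-4-one | COc1cc(-c2cc(=O)c3c(O)cc(O)cc3o2)cc(OC)c1O[C@H]1COC(C)(C)O[C@@H]1c1ccc(OCc2ccccc2)cc1 | intermediate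
22 | 2-[4-{[(1R,2S)-1-[4-(benzyloxy)phenyl]-1,3-dihydroxypropan-2-yl]oxy}-3,5-dimethoxyphenyl]-5,7-dihydroxy-4H-chromen-4-one | COc1cc(-c2cc(=O)c3c(O)cc(O)cc3o2)cc(OC)c1O[C@@H](CO)[C@H](O)c1ccc(OCc2ccccc2)cc1 | intermediate
23 | (−)-(7''R,8''S)-4'',5,7-trihydroxy-3',5'-dimethoxy-4',8''-oxyflavonolignan-7'',9''-diol | COc1cc(-c2cc(=O)c3c(O)cc(O)cc3o2)cc(OC)c1O[C@@H](CO)[C@H](O)c1ccc(O)cc1 | target

**Step count**

Total: 12 steps. Longest linear sequence: 11 steps (steps 1–6 and 8–12, from 4-bromo-2,6-dimethoxyphenol); step 7 is a one-step side branch.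

**Steps most likely to fail**

Step 9 (Claisen folding). The chain may fold in the aldol sense instead (chain C2 carbanion adding to the C7 ketone, then dehydration to a styryl-resorcylate). An enolate carbon or oxygen may also add in conjugate fashion to C9, or the ester may be O-acylated to a 4-hydroxy-2-pyranone, so that the triketide is consumed before the C4a–C8a bond forms. The fallback gives up the folding and uses a ready-made phloroglucinol ring. It sets out from 12: bromine–lithium exchange (n-BuLi, THF, −78 °C) and formylation with DMF would give 4-{[(4R,5S)-4-[4-(benzyloxy)phenyl]-2,2-dimethyl-1,3-dioxan-5-yl]oxy}-3,5-dimethoxybenzaldehyde F1. Claisen–Schmidt condensation of F1 with purchased 1-[2,4-bis(benzyloxy)-6-hydroxyphenyl]ethanone (KOH, EtOH–THF, rt) would give the 4',6'-bis(benzyloxy)-2'-hydroxychalcone F2. Oxidative cyclisation with catalytic I2 in DMSO at 120 °C would give the 5,7-bis(benzyloxy)flavone acetonide F3, aqueous AcOH the 5,7,4''-tri-O-benzyl flavonolignan diol F4, and hydrogenolysis of all three benzyl ethers (H2, Pd/C) comes back to the route at 23.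

Step 3 (anti-aldol). The anti selectivity or the facial control may erode, because the aryloxy oxygen and its ortho-methoxy groups can compete with the imide carbonyls for magnesium, and slow addition to the electron-rich aldehyde leaves room for retro-aldol equilibration. The fallback replaces the anti-aldol by a syn-aldol followed by inversion of the carbinol centre. It sets out from 4: acylation of (R)-4-benzyloxazolidin-2-one through mixed anhydride 6 would give (R)-4-benzyl-3-[2-(4-bromo-2,6-dimethoxyphenoxy)acetyl]oxazolidin-2-one F5. The dibutylboron enolate (Bu2BOTf, iPr2NEt, CH2Cl2, −78 °C) and 8 would give the Evans syn adduct (R)-4-benzyl-3-[(2R,3S)-3-[4-(benzyloxy)phenyl]-2-(4-bromo-2,6-dimethoxyphenoxy)-3-hydroxypropanoyl]oxazolidin-2-one F6. Mitsunobu inversion with 4-nitrobenzoic acid (PPh3, DIAD, THF, 0 °C) would give the (2R,3R) 4-nitrobenzoate F7, and LiBH4 would cleave both the ester and the auxiliary and come back to the route at 11.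

Step 8 (trianion acylation). Conjugate addition to the cinnamoyl amide may compete, trianion formation may be incomplete with self-condensation of the methyl ester, and the triketo ester may lactonise to a pyranone during the acidic quench. The fallback masks the ester terminus as a dioxinone until the chain is complete. It sets out from 14: purchased 2,2,6-trimethyl-4H-1,3-dioxin-4-one would be deprotonated (LDA, THF, −78 °C) and acetylated with N-acetylimidazole to 2,2-dimethyl-6-(2-oxopropyl)-4H-1,3-dioxin-4-one F8. Double deprotonation of F8 (LDA, 2 equiv) and acylation with 14 would give 6-[(E)-6-aryl-2,4-dioxohex-5-en-1-yl]-2,2-dimethyl-4H-1,3-dioxin-4-one F9 (aryl = the ring B unit of 14). Heating F9 with methanol in toluene (110 °C; retro-[4+2] loss of acetone and capture by methanol) comes back to the route at 18.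

**Further compounds**

F1 | step 9 | 4-{[(4R,5S)-4-[4-(benzyloxy)phenyl]-2,2-dimethyl-1,3-dioxan-5-yl]oxy}-3,5-dimethoxybenzaldehyde | COc1cc(C=O)cc(OC)c1O[C@H]1COC(C)(C)O[C@@H]1c1ccc(OCc2ccccc2)cc1
F2 | step 9 | (E)-1-[2,4-bis(benzyloxy)-6-hydroxyphenyl]-3-[4-{[(4R,5S)-4-[4-(benzyloxy)phenyl]-2,2-dimethyl-1,3-dioxan-5-yl]oxy}-3,5-dimethoxyphenyl]prop-2-en-1-one | COc1cc(/C=C/C(=O)c2c(O)cc(OCc3ccccc3)cc2OCc2ccccc2)cc(OC)c1O[C@H]1COC(C)(C)O[C@@H]1c1ccc(OCc2ccccc2)cc1
F3 | step 9 | 5,7-bis(benzyloxy)-2-[4-{[(4R,5S)-4-[4-(benzyloxy)phenyl]-2,2-dimethyl-1,3-dioxan-5-yl]oxy}-3,5-dimethoxyphenyl]-4H-chromen-4-one | COc1cc(-c2cc(=O)c3c(OCc4ccccc4)cc(OCc4ccccc4)cc3o2)cc(OC)c1O[C@H]1COC(C)(C)O[C@@H]1c1ccc(OCc2ccccc2)cc1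
F4 | step 9 | 5,7-bis(benzyloxy)-2-[4-{[(1R,2S)-1-[4-(benzyloxy)phenyl]-1,3-dihydroxypropan-2-yl]oxy}-3,5-dimethoxyphenyl]-4H-chromen-4-one | COc1cc(-c2cc(=O)c3c(OCc4ccccc4)cc(OCc4ccccc4)cc3o2)cc(OC)c1O[C@@H](CO)[C@H](O)c1ccc(OCc2ccccc2)cc1
F5 | step 3 | (R)-4-benzyl-3-[2-(4-bromo-2,6-dimethoxyphenoxy)acetyl]oxazolidin-2-one | COc1cc(Br)cc(OC)c1OCC(=O)N1[C@H](Cc2ccccc2)COC1=O
F6 | step 3 | (R)-4-benzyl-3-[(2R,3S)-3-[4-(benzyloxy)phenyl]-2-(4-bromo-2,6-dimethoxyphenoxy)-3-hydroxypropanoyl]oxazolidin-2-one | COc1cc(Br)cc(OC)c1O[C@@H](C(=O)N1[C@H](Cc2ccccc2)COC1=O)[C@@H](O)c1ccc(OCc2ccccc2)cc1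
F7 | step 3 | (1R,2R)-3-[(R)-4-benzyl-2-oxooxazolidin-3-yl]-1-[4-(benzyloxy)phenyl]-2-(4-bromo-2,6-dimethoxyphenoxy)-3-oxopropyl 4-nitrobenzoate | COc1cc(Br)cc(OC)c1O[C@@H](C(=O)N1[C@H](Cc2ccccc2)COC1=O)[C@H](OC(=O)c1ccc(cc1)[N+](=O)[O-])c1ccc(OCc2ccccc2)cc1
F8 | step 8 | 2,2-dimethyl-6-(2-oxopropyl)-4H-1,3-dioxin-4-one | CC(=O)CC1=CC(=O)OC(C)(C)O1
F9 | step 8 | 6-[(E)-6-[4-{[(4R,5S)-4-[4-(benzyloxy)phenyl]-2,2-dimethyl-1,3-dioxan-5-yl]oxy}-3,5-dimethoxyphenyl]-2,4-dioxohex-5-en-1-yl]-2,2-dimethyl-4H-1,3-dioxin-4-one | CC1(C)OC(=CC(=O)O1)CC(=O)CC(=O)/C=C/c1cc(OC)c(O[C@H]2COC(C)(C)O[C@@H]2c2ccc(OCc3ccccc3)cc2)c(OC)c1
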